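The numbers in the tables stem from a simulated flask with made-up constants.

Target above 100% of the substrate charged was impossible if one substrate gave one target, and that was where I expected the bench rule "target follows the partner charged" to break.

| flask | substrate | coupling partner | transfer agent | initiator | remark | time |
|---|---|---|---|---|---|---|
| theta | 11 mM | 0.83 equiv (in portions, 4) | 3.3 mM | 2.3 mol% | run made earlier; portions every 15 h |  |
| alpha | 11 mM | 1.4 equiv (in portions, 4) | 3.3 mM | 2.3 mol% | run made earlier; portions every 15 h |  |
| red | 11 mM | 1.90 equiv | 3.30 mM | 2.3 mol% | everything together at the start | 5.0 d |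
| amber | 11 mM | 0.950 equiv (in portions, 4) | 3.30 mM | 2.3 mol% | the portions of coupling partner follow each other after 15 h, the first at the start | 5.0 d |

| run | time / d | target / % |
|---|---|---|
| theta | 0.250 | 2.2 |
| theta | 0.625 | 5.6 |
| theta | 1.25 | 9.9 |
| theta | 2.08 | 20.8 |
| theta | 2.50 | 24.5 |
| theta | 4.00 | 36.5 |
| alpha | 0.250 | 4.0 |
| alpha | 0.500 | 6.3 |
| alpha | 0.833 | 10.8 |
| alpha | 1.25 | 16.9 |
| alpha | 2.00 | 32.8 |
| alpha | 4.00 | 53.9 |

(readings scatter by 1 percentage point)

- the flask that ends with the higher amount of target, in percent of the substrate charged, or "neither" when 2 percentage points or less lies between them (red / amber / neither)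
- final target, as a percentage of the substrate charged, in red
- final target, as a percentage of the substrate charged, in amber

- the numbers in the tables scatter by 1 percentage point (one standard deviation)
- a reading or a percentage of target counts all its forms, free or not

I tested the rule on the two earlier runs. At 4.00 d alpha had 1.69 times the coupling partner of theta, but 1.48 times its target. Those ratios gave 0.746 as the charge exponent, the logarithm of the target ratio over that of the charge ratio; the bench rule needs 1, and this reading carries the scatter of the table. Near 2.00 d the same exponent read 0.871, so it drifted down as target built up.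

For amber I started from theta, the nearer charge with the same dosing: the exponent gave 40.4% at 4.00 d, and theta's last pace carried on to 5.0 d gave 48.4%. At that share, the bench rule reached the whole substrate at 1.96, and red's 1.90 equiv stood just below this border, with substrate as its limiting reagent. So I dropped the rule for red and scaled alpha by the exponent, which gave 67.7%. That figure belonged to 4.00 d; I added nothing for the last day and took it as red's end, which was a judgement of mine and not a reckoning. Red led amber by 19 percentage points, more than the margin.

The forecast said red, with 74% in red and 46% in amber: "Red, with everything at the start, uses partner at full concentration while k is highest".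

Red ended at 65.9% and amber at 46.3%, so red gave more.

    substrate + initiating radical → capped initiator + first chain carrier (k = 20000 L mol⁻¹ s⁻¹)
    substrate + second chain carrier → by-product + first chain carrier (k = 2.40 × 10⁶ L mol⁻¹ h⁻¹)
    2 first chain carrier → ended chains A (k = 1.00 × 10⁸ L mol⁻¹ s⁻¹)
    transfer agent + first chain carrier → side product + idle radical (kL = 4.80 × 10⁵ L mol⁻¹ h⁻¹)
    initiator → 2 initiating radical (k = 0.0180 h⁻¹)
    substrate + target ⇌ idle adduct, settled at all times (K = 3700 L mol⁻¹)
    2 second chain carrier → ended chains B (k = 1.00 × 10⁶ L mol⁻¹ s⁻¹)
    2 idle radical → ended radicals (k = 2.30 × 10⁷ L mol⁻¹ s⁻¹)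
    coupling partner + first chain carrier → target + second chain carrier (k = 6.20 × 10⁶ L mol⁻¹ h⁻¹)

My reckoning stood 1.8 points above red and 2.1 points above amber. Red ended with 2.1% of its substrate free and 65% of its coupling partner unused. From amber to red, dosing aside, the charge exponent came to 0.508, below my 0.746. A neighbouring flask, like red but with 0.470 equiv of coupling partner, ended at 30.1%, and from it to red the exponent was 0.561.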